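## Retrosynthetic overview
1. The acid comes from its methyl ester. The C1 methyl of the cyclopentene comes from Me-coupling of an enol triflate of a trans-fused hydrindanone, so the ketone is a handle.
2. The hydrindanone comes from one type-1 intramolecular Diels–Alder (IMDA) of an (E)-4-oxo-2-enoate onto the end of an all-E tetraene. It forms both rings, the vicinal quaternary C6–C7 bond and four stereocentres at once.
3. The IMDA substrate comes from a methyl ketone by aldol condensation with methyl pyruvate.
4. The methyl ketone, with its allylic CH(CH3) centre, comes from BINOL-catalysed asymmetric conjugate alkenylation of (E)-pent-3-en-2-one with an all-E tetraenyl-Bpin. That tetraenyl-Bpin is built by iterative Wittig/HWE from the carboalumination–borylation product of propargyl alcohol.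

**Assumptions (one line each)**
- The target's CH(CH3) stereocentre is (R) in the open-chain ketone 10, and the BINOL enantiomer named in Step 6 is assumed to deliver that enantiomer; the antipode gives ent-target.
- The IMDA is assumed to proceed through a tether-exo/ester-endo chair-like TS with the C3-methyl pseudo-equatorial. This gives the trans-fused, all-cis-related pattern required by the target SMILES.
- Kinetic enolisation at C2 (CH2) in Step 10 is assumed not to epimerise C7a.

## Route

**Step 1**
Reactants: 1 propargyl alcohol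
Product: 2 (2E)-2-methyl-3-(4,4,5,5-tetramethyl-1,3,2-dioxaborolan-2-yl)prop-2-en-1-ol
Conditions: Me3Al, Cp2ZrCl2 (20 mol%), CH2Cl2, 0 °C→rt; then iPrOBpin, −78 °C→rt
Reagents that add atoms: trimethylaluminium, C[Al](C)C (supplies C-Me); 2-isopropoxy-4,4,5,5-tetramethyl-1,3,2-dioxaborolane, CC(C)OB1OC(C)(C)C(C)(C)O1 (supplies Bpin)
Why: Negishi syn-methylalumination puts Me on the internal carbon and Al on the terminal carbon, giving the (E)-trisubstituted vinylalane, which is trapped as the boronate with retention of geometry.

**Step 2**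
Reactants: 2
Product: 3 (2E)-2-methyl-3-(Bpin)prop-2-enal
Conditions: MnO2 (10 equiv), CH2Cl2, rt
Reagents that add atoms: none
Why: MnO2 oxidises the allylic alcohol chemoselectively, leaving the C–B bond and alkene geometry intact.

**Step 3**
Reactants: 3; 4 2-(triphenylphosphoranylidene)propanal
Product: 5 (2E,4E)-2,4-dimethyl-5-(Bpin)penta-2,4-dienal
Conditions: PhMe, 80 °C, 12 h
Reagents that add atoms: none
Why: Wittig olefination with a stabilised ylide gives the E-2-methyl-enal, which becomes the (E) diene unit that will react in the IMDA.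

**Step 4**
Reactants: 5; 4
Product: 6 (2E,4E,6E)-2,4,6-trimethyl-7-(Bpin)hepta-2,4,6-trienal
Conditions: PhMe, 80 °C, 12 h
Reagents that add atoms: none
Why: The same E-selective Wittig extension adds the next CH=C(CH3) unit of the isoprenoid-like chain.

**Step 5**
Reactants: 6; 7 diethyl benzylphosphonate
Product: 8 2-[(1E,3E,5E,7E)-2,4,6-trimethyl-8-phenylocta-1,3,5,7-tetraen-1-yl]-4,4,5,5-tetramethyl-1,3,2-dioxaborolane
Conditions: NaH, THF, 0 °C→rt
Reagents that add atoms: none
Why: Horner–Wadsworth–Emmons olefination gives the (E)-styryl terminus, completing the all-E tetraene side chain.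

**Step 6**
Reactants: 8; 9 (E)-pent-3-en-2-one
Product: 10 (4R,5E,7E,9E,11E)-4,6,8,10-tetramethyl-12-phenyldodeca-5,7,9,11-tetraen-2-one
Conditions: (S)-3,3'-bis[3,5-(CF3)2C6H3]-BINOL (15 mol%), iPrOH (2 equiv), PhMe, 40 °C, 48 h
Reagents that add atoms: none
Why: This is a BINOL-catalysed asymmetric conjugate alkenylation (Chong-type). Exchange at boron gives a chiral boronate that delivers the alkenyl group through a chair-like six-membered TS to the β-carbon of the enone, creating the allylic CH(CH3) stereocentre, the first in the route, as (R) with retention of the E-alkene.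

**Step 7**
Reactants: 10; 11 methyl pyruvate
Product: 12 methyl (6R,7E,9E,11E,13E)-2-hydroxy-2,6,8,10,12-pentamethyl-4-oxo-14-phenyltetradeca-7,9,11,13-tetraenoate (C2 epimer mixture)
Conditions: LDA (1.05 equiv), THF, −78 °C; then 11, −78 °C
Reagents that add atoms: none
Why: A kinetic aldol reaction: LDA deprotonates the methyl group rather than the branched CH2, and the enolate adds to the highly electrophilic pyruvate ketone; the C2 stereocentre is destroyed in the next step.

**Step 8**
Reactants: 12
Product: 13 methyl (2E,6R,7E,9E,11E,13E)-2,6,8,10,12-pentamethyl-4-oxo-14-phenyltetradeca-2,7,9,11,13-pentaenoate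
Conditions: MsCl, Et3N, CH2Cl2, 0 °C; then DBU, 0 °C→rt, dark
Reagents that add atoms: none
Why: Mesylation followed by E1cB elimination toward the ketone-activated C3–H gives the thermodynamic (E) 4-oxo-2-enoate, a fumarate-like dienophile.

**Step 9**
Reactants: 13
Product: 14 methyl 3,4,6,7-tetramethyl-6-[(1E,3E)-2-methyl-4-phenylbuta-1,3-dien-1-yl]-1-oxo-2,3,3a,6,7,7a-hexahydro-1H-indene-7-carboxylate. It is trans-fused, with the configuration of the target at all five stereocentres.
Conditions: Schreiner thiourea (20 mol%), BHT (5 mol%), PhMe (0.005 M), 60 °C, 48 h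
Reagents that add atoms: none
Why: Proposed new method: a type-1 intramolecular Diels–Alder (concerted, asynchronous [4+2]) of the fumarate-like ketoenoate onto the (E,E)-diene terminus that carries a methyl and a dienyl group. Thiourea double H-bonding lowers the dienophile LUMO so that the hindered quaternary–quaternary C6–C7 bond forms below the temperature at which the polyene decomposes. A tether-exo/ester-endo chair-like TS with the C3-methyl pseudo-equatorial sets C3a, C6, C7 and C7a relative to the existing C3 centre. The closest known reactions are Lewis-acid/H-bond-donor-promoted type-1 IMDA of 1,3,8-nonatrienes and thiourea-catalysed Diels–Alder of enones; neither has been shown for this diene-terminus/ketoenoate pair.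

**Step 10**
Reactants: 14
Product: 15 methyl 3,4,6,7-tetramethyl-6-[(1E,3E)-2-methyl-4-phenylbuta-1,3-dien-1-yl]-1-(triflyloxy)-3a,6,7,7a-tetrahydro-3H-indene-7-carboxylate
Conditions: KHMDS, THF, −78 °C; then PhNTf2, −78→0 °C
Reagents that add atoms: N-phenylbis(trifluoromethanesulfonimide), O=S(=O)(C(F)(F)F)N(c1ccccc1)S(=O)(=O)C(F)(F)F (supplies the triflate)
Why: Kinetic deprotonation at the unhindered C2-H2 gives the Δ1,2-enol triflate regioselectively; the ester has no α-H, and C7a is not touched.

**Step 11**
Reactants: 15
Product: 16 methyl 1,3,4,6,7-pentamethyl-6-[(1E,3E)-2-methyl-4-phenylbuta-1,3-dien-1-yl]-3a,6,7,7a-tetrahydro-3H-indene-7-carboxylate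
Conditions: Pd(PPh3)4 (5 mol%), Me2Zn, LiCl, THF, 50 °C
Reagents that add atoms: dimethylzinc, C[Zn]C (supplies the C1 methyl)
Why: Negishi coupling of the vinyl triflate installs the trisubstituted cyclopentene methyl, and the double bond stays at C1=C2.

**Step 12**
Reactants: 16
Product: 17 target acid, (3R,3aS,6S,7R,7aR)-1,3,4,6,7-pentamethyl-6-[(1E,3E)-2-methyl-4-phenylbuta-1,3-dien-1-yl]-3a,6,7,7a-tetrahydro-3H-indene-7-carboxylic acid (27-nor-zyggomphic acid B). The indene numbering here is my own descriptive numbering.
Conditions: n-PrSLi, HMPA, THF, 0 °C→rt; then aqueous H3O+ workup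
Reagents that add atoms: none
Why: Thiolate SN2 attack at the ester O-methyl group cleaves the methyl ester of this acyl-hindered, doubly α-quaternary centre without touching any stereocentre or alkene.

## Compound list
1 | propargyl alcohol | C#CCO | starting material
2 | (2E)-2-methyl-3-(Bpin)prop-2-en-1-ol | OC/C(C)=C/B1OC(C)(C)C(C)(C)O1 | intermediate
3 | (2E)-2-methyl-3-(Bpin)prop-2-enal | O=C/C(C)=C/B1OC(C)(C)C(C)(C)O1 | intermediate
4 | 2-(triphenylphosphoranylidene)propanal | CC(C=O)=P(c1ccccc1)(c1ccccc1)c1ccccc1 | starting material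
5 | (2E,4E)-2,4-dimethyl-5-(Bpin)penta-2,4-dienal | O=C/C(C)=C/C(C)=C/B1OC(C)(C)C(C)(C)O1 | intermediate
6 | (2E,4E,6E)-2,4,6-trimethyl-7-(Bpin)hepta-2,4,6-trienal | O=C/C(C)=C/C(C)=C/C(C)=C/B1OC(C)(C)C(C)(C)O1 | intermediate
7 | diethyl benzylphosphonate | CCOP(=O)(Cc1ccccc1)OCC | starting material
8 | tetraenyl-Bpin (1E,3E,5E,7E) | CC1(C)OB(OC1(C)C)/C=C(C)/C=C(C)/C=C(C)/C=C/c1ccccc1 | intermediate
9 | (E)-pent-3-en-2-one | C/C=C/C(C)=O | starting material
10 | (4R,5E,7E,9E,11E)-4,6,8,10-tetramethyl-12-phenyldodeca-5,7,9,11-tetraen-2-one | CC(=O)C[C@@H](C)/C=C(C)/C=C(C)/C=C(C)/C=C/c1ccccc1 | intermediate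
11 | methyl pyruvate | COC(=O)C(C)=O | starting material
12 | aldol adduct (C2 epimer mixture) | COC(=O)C(C)(O)CC(=O)C[C@@H](C)/C=C(C)/C=C(C)/C=C(C)/C=C/c1ccccc1 | intermediate
13 | (2E)-4-oxo-2-enoate IMDA precursor | COC(=O)/C(C)=C/C(=O)C[C@@H](C)/C=C(C)/C=C(C)/C=C(C)/C=C/c1ccccc1 | intermediate
14 | trans-fused hydrindanone methyl ester | CC1=C[C@](C)(/C=C(C)/C=C/c2ccccc2)[C@](C)(C(=O)OC)[C@H]2C(=O)C[C@@H](C)[C@H]12 | intermediate
15 | enol triflate | CC1=C[C@](C)(/C=C(C)/C=C/c2ccccc2)[C@](C)(C(=O)OC)[C@H]2C(OS(=O)(=O)C(F)(F)F)=C[C@@H](C)[C@H]12 | intermediate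
16 | methyl ester of target | CC1=C[C@](C)(/C=C(C)/C=C/c2ccccc2)[C@](C)(C(=O)OC)[C@H]2C(C)=C[C@@H](C)[C@H]12 | intermediate
17 | 27-nor-zyggomphic acid B | CC1=C[C@](C)(/C=C(C)/C=C/c2ccccc2)[C@](C)(C(=O)O)[C@H]2C(C)=C[C@@H](C)[C@H]12 | target

## Totals
Total steps: 12. Longest linear sequence: 12 (from propargyl alcohol).

**Three steps most likely to fail**
1. **Step 9 (the proposed new IMDA).** The hindered quaternary–quaternary bond formation may be slow, and the cis/trans ring-fusion or facial selectivity may be poor.
   - Fallback (known chemistry): use methyl glyoxylate instead of pyruvate in Step 7, so the fumarate-type dienophile lacks the α-methyl. The IMDA then forms only one quaternary centre, and Steps 10–11 follow. The ester α-methyl is then installed by LDA/MeI α-methylation, with the enolate attacked anti to the side chain.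
2. **Step 6 (asymmetric conjugate alkenylation).** A hindered trisubstituted tetraenyl pinacol boronate may be unreactive in BINOL exchange, or the ee may be low.
   - Fallback: Rh(I)/BINAP-catalysed Hayashi–Miyaura 1,4-addition of the corresponding tetraenylboronic acid to (E)-pent-3-en-2-one.
3. **Step 5 (HWE on a base-sensitive tetraenyl boronate).** The C–B bond may not survive the NaH conditions, or the polyenyl boronate may be unstable.
   - Fallback: carry the vinyl iodide from Step 1 (Me3Al/Cp2ZrCl2, then I2) through the MnO2, Wittig, Wittig and HWE sequence. Convert the tetraenyl iodide to the boronate only at the end by Miyaura borylation, which reverses the order of bond constructions.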